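**Plan**
1. Retrosynthetic cuts: first the C19–O acyl bond, then the C12–C13 sp3–sp2 bond (dienyl Grignard reagent). Then one reconnection: C12 and C17 are joined through one extra carbon. This turns C8, C9, C11, C12 and C17 into the aromatic ring C of podocarpic acid.
2. Enabling feature: on ring B, C8 carries an equatorial O and a one-carbon branch (C17), and its neighbour C9 carries the two-carbon arm C11–C12. This is what remains of a benzene ring fused at C8–C9 after three events: scission of the bond next to the phenol carbon C12, closure of CO2H-12 on C8, and loss of the sixth carbon as CO2.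
3. Forward order: rings A and B are bought intact. Ring C goes from phenol to o-quinone, then through peracid scission and muconolactonisation (C8–O), hydrogenation (C9–H) and decarboxylation (C17 methyl). The lactone is then converted to the iodide, the diene is coupled on, and the ester is made last.
4. Stereochemistry: C4 (axial C19), C5 and C10 come from (+)-podocarpic acid. C8 is fixed by the geometry of a planar butenolide on the locked chair of ring B. C9 is fixed by α-face hydrogenation.

Key step: step 3

Remark: the SMILES is read as (4S,5R,8R,9R,10S), that is, normal labdane series, 8α-OH, acyloxy group on the axial C19. Labdane numbering is used throughout. Podocarpane C14 is labdane C17, and podocarpane C13 is the carbon that leaves as CO2.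

Step 1
Reactants: 1 (+)-podocarpic acid
Product: 2 methyl podocarpate
Conditions: MeI, KHCO3, DMF, rt
Reagents that add atoms: iodomethane, CI
Why: SN2 O-alkylation of the carboxylate avoids attack at the hindered axial C19 carbonyl, and bicarbonate is too weak a base to ionise the phenol, so only the acid should be methylated; the ester then protects C19 up to step 11.

Step 2
Reactants: 2 methyl podocarpate
Product: 3 methyl 12,13-dioxopodocarpa-8(14),9(11)-dien-19-oate (ring-C o-quinone)
Conditions: IBX (1.1 equiv), DMF, rt, dark; used at once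
Reagents that add atoms: IBX (2-iodoxybenzoic acid), O=C1OI(=O)(O)c2ccccc12
Why: IBX ortho-oxygenation of a phenol (aryloxy-iodane, intramolecular O transfer, collapse to the o-quinone) should go to C13, because the other ortho carbon C11 sits in the bay under C1H2 and the C20 methyl group, the same bias that directs electrophiles to C13 of podocarpates.

Step 3
Reactants: 3 ring-C o-quinone
Product: 6 methyl 17-carboxy-12-oxo-8α,12-epoxy-13,14,15,16-tetranorlabd-9(11)-en-19-oate (butenolide acid), via muconic anhydride 4 (not isolated), via muconic diacid 5 (not isolated)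
Conditions: mCPBA (1.1 equiv), CH2Cl2, 0 °C; then THF–H2O, TsOH (cat.), rt
Reagents that add atoms: mCPBA, O=C(OO)c1cccc(Cl)c1; water, O
Why: The peracid adds to a quinone carbonyl and the neighbouring acyl carbon migrates to oxygen (Baeyer–Villiger type), which places O between C12 and C13 whichever carbonyl is attacked and gives the seven-membered anhydride 4; water opens 4 to diacid 5, whose two exocyclic alkenes keep the cis geometry of the former ring, so that CO2H-12 lies next to C8 and CO2H-13 next to C9. The closest known reaction types are the peracid cleavage of o-benzoquinones to muconic anhydrides and the acid-induced cycloisomerisation of 3,4-dialkyl-cis,cis-muconic acids to muconolactones. The one ring that closes is the butenolide (O, C12, C11, C9, C8), by 5-exo-trig oxa-Michael attack of CO2H-12 on C8, the β-carbon of the protonated C8=C17–CO2H unit, with the proton ending on C17. The new stereocentre C8 is controlled by ring geometry: a planar butenolide on the sp2 carbon C9 needs an O–C8–C9–C10 torsion near 180°, which in the chair of ring B locked by the trans-decalin is the equatorial (α) bond, so that C17 is forced axial (β), whereas β-closure would need a boat. The selectivity needed is C8 against C9 as acceptor, with a stop before the bis-lactone: attack at C9 is attack at a neopentyl-type carbon beside quaternary C10 and would create two adjacent fully substituted carbons, so closure at C8, flanked by C7H2, should win kinetically and, the addition being reversible in acid, thermodynamically. The step also tells the two carboxyl groups apart (C12 as lactone, C13 as the only free acid), while the hindered C19 ester and the electron-poor alkenes are inert to the peracid.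

Step 4
Reactants: 6 butenolide acid
Product: 7 methyl 17-carboxy-12-oxo-8α,12-epoxy-13,14,15,16-tetranorlabdan-19-oate (9α-H lactone acid)
Conditions: H2 (4 atm), PtO2, EtOAc, rt
Reagents that add atoms: none
Why: Heterogeneous syn-hydrogenation of a butenolide, in which the β face of C9=C11 is walled off by the axial groups on C8 (CH2CO2H) and C10 (CH3), so hydrogen should arrive from the α face and set 9α-H (equatorial C11, trans-fused lactone); Pt is chosen over Pd to spare the allylic C8–O bond.

Step 5
Reactants: 7 lactone acid
Product: 8 methyl 12-oxo-8α,12-epoxy-13,14,15,16-tetranorlabdan-19-oate (19-carbomethoxy analogue of sclareolide)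
Conditions: 9-mesityl-10-phenylacridinium BF4 (5 mol %), (PhS)2 (10 mol %), i-Pr2NEt (20 mol %), CF3CH2OH, 450 nm, rt
Reagents that add atoms: none
Why: Photoredox hydrodecarboxylation, in which the excited acridinium oxidises the carboxylate, CO2 leaves and the primary C17 radical takes H from thiophenol formed in situ faster than a β-acyloxy shift can occur, while working on the carboxylate avoids β-elimination of the lactone oxygen; no stereocentre is touched.

Step 6
Reactants: 8 lactone ester
Product: 9 methyl 8α,12-dihydroxy-13,14,15,16-tetranorlabdan-19-oate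
Conditions: LiBH4, THF, 0 °C → rt
Reagents that add atoms: none
Why: Chemoselective hydride reduction, in which the γ-lactone is opened to the diol whereas the axial neopentyl C19 ester, which needs forcing hydride conditions, should stay untouched.

Step 7
Reactants: 9 diol ester
Product: 11 methyl 12-hydroxy-8α-(triethylsilyloxy)-13,14,15,16-tetranorlabdan-19-oate, via bis-TES ether 10 (not isolated)
Conditions: TESOTf (2.5 equiv), 2,6-lutidine, CH2Cl2, 0 °C; then MeOH, PPTS (cat.), 0 °C
Reagents that add atoms: triethylsilyl triflate, CC[Si](CC)(CC)OS(=O)(=O)C(F)(F)F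
Why: Exhaustive silylation with the triflate reaches the tertiary 8-OH, and acid-catalysed methanolysis then removes only the unhindered primary silyl ether, so O-8 is masked before C12 becomes an electrophile (a free 8-OH would close a tetrahydrofuran ring on C12).

Step 8
Reactants: 11 primary alcohol
Product: 12 methyl 12-iodo-8α-(triethylsilyloxy)-13,14,15,16-tetranorlabdan-19-oate
Conditions: I2, PPh3, imidazole, CH2Cl2, 0 °C → rt
Reagents that add atoms: iodine, II
Why: Appel-type iodination (SN2 of iodide on the primary alkoxyphosphonium ion) under imidazole buffering, which a tertiary TES ether and the ester tolerate.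

Step 9
Reactants: 13 chloroprene (2-chlorobuta-1,3-diene)
Product: 14 buta-1,3-dien-2-ylmagnesium chloride (THF solution, used directly)
Conditions: Mg turnings, ZnCl2 (cat.), THF, 50 °C
Reagents that add atoms: magnesium, [Mg]
Why: Direct magnesium insertion into the vinylic C–Cl bond of chloroprene, a known preparation of the 2-dienyl Grignard reagent when zinc chloride is present as activator.

Step 10
Reactants: 12 iodide; 14 buta-1,3-dien-2-ylmagnesium chloride
Product: 15 methyl 8α-(triethylsilyloxy)labda-13(16),14-dien-19-oate
Conditions: Li2CuCl4 (5 mol %), THF, −10 → 10 °C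
Reagents that add atoms: none
Why: Copper-catalysed Kumada-type alkyl–alkenyl cross-coupling of a primary iodide with the 2-dienyl Grignard reagent, a known entry to 2-alkylbuta-1,3-dienes, with the hindered ester and the silyl ether as spectators.

Step 11
Reactants: 15 diene ester
Product: 16 8α-(triethylsilyloxy)labda-13(16),14-dien-19-ol
Conditions: LiAlH4, THF, reflux
Reagents that add atoms: none
Why: Forcing LiAlH4 reduction of the hindered ester to the neopentyl C19 alcohol; an unactivated 1,3-diene and a tertiary silyl ether are inert to hydride.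

Step 12
Reactants: 16 C19 alcohol; 17 (E)-4-methoxycinnamic acid
Product: 18 8α-(triethylsilyloxy)labda-13(16),14-dien-19-yl (E)-4-methoxycinnamate
Conditions: EDC·HCl, DMAP, CH2Cl2, rt → 40 °C
Reagents that add atoms: none
Why: Steglich esterification through the acylpyridinium ion, which acylates the hindered but primary 19-OH while O-8 is still silylated and the E alkene of the acid is not touched.

Step 13
Reactants: 18 silyl ether
Product: 19 8α-hydroxylabda-13(16),14-dien-19-yl (E)-4-methoxycinnamate (target)
Conditions: HF·pyridine, pyridine, THF, 0 °C → rt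
Reagents that add atoms: none
Why: Fluoride-driven Si–O cleavage under pyridine buffering, mild enough for the tertiary alcohol, the diene and the cinnamate.

**Compound list**
1 | (+)-podocarpic acid, (4S,5R,10S)-12-hydroxypodocarpa-8,11,13-trien-19-oic acid | Oc1ccc2c(c1)[C@@]3(C)CCC[C@](C)(C(=O)O)[C@@H]3CC2 | starting material
2 | methyl podocarpate | Oc1ccc2c(c1)[C@@]3(C)CCC[C@](C)(C(=O)OC)[C@@H]3CC2 | intermediate
3 | methyl 12,13-dioxopodocarpa-8(14),9(11)-dien-19-oate | O=C1C(=O)C=C2C(=C1)[C@@]3(C)CCC[C@](C)(C(=O)OC)[C@@H]3CC2 | intermediate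
4 | muconic anhydride (O inserted between C12 and C13, oxepine-2,7-dione fused at C8–C9) | O=C1OC(=O)C=C2C(=C1)[C@@]3(C)CCC[C@](C)(C(=O)OC)[C@@H]3CC2 | intermediate
5 | cis,cis-muconic diacid (12,13-seco diacid, exocyclic alkenes C9=C11 and C8=C17) | O=C(O)/C=C1/[C@@]2(C)CCC[C@](C)(C(=O)OC)[C@@H]2CC/C1=C/C(=O)O | intermediate
6 | methyl 17-carboxy-12-oxo-8α,12-epoxy-13,14,15,16-tetranorlabd-9(11)-en-19-oate | O=C1C=C2[C@@]3(C)CCC[C@](C)(C(=O)OC)[C@@H]3CC[C@@]2(CC(=O)O)O1 | intermediate
7 | methyl 17-carboxy-12-oxo-8α,12-epoxy-13,14,15,16-tetranorlabdan-19-oate | O=C1C[C@@H]2[C@@]3(C)CCC[C@](C)(C(=O)OC)[C@@H]3CC[C@@]2(CC(=O)O)O1 | intermediate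
8 | methyl 12-oxo-8α,12-epoxy-13,14,15,16-tetranorlabdan-19-oate | O=C1C[C@@H]2[C@@]3(C)CCC[C@](C)(C(=O)OC)[C@@H]3CC[C@@]2(C)O1 | intermediate
9 | methyl 8α,12-dihydroxy-13,14,15,16-tetranorlabdan-19-oate | OCC[C@@H]1[C@@]2(C)CCC[C@](C)(C(=O)OC)[C@@H]2CC[C@@]1(C)O | intermediate
10 | methyl 8α,12-bis(triethylsilyloxy)-13,14,15,16-tetranorlabdan-19-oate | CC[Si](CC)(CC)OCC[C@@H]1[C@@]2(C)CCC[C@](C)(C(=O)OC)[C@@H]2CC[C@@]1(C)O[Si](CC)(CC)CC | intermediate
11 | methyl 12-hydroxy-8α-(triethylsilyloxy)-13,14,15,16-tetranorlabdan-19-oate | OCC[C@@H]1[C@@]2(C)CCC[C@](C)(C(=O)OC)[C@@H]2CC[C@@]1(C)O[Si](CC)(CC)CC | intermediate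
12 | methyl 12-iodo-8α-(triethylsilyloxy)-13,14,15,16-tetranorlabdan-19-oate | ICC[C@@H]1[C@@]2(C)CCC[C@](C)(C(=O)OC)[C@@H]2CC[C@@]1(C)O[Si](CC)(CC)CC | intermediate
13 | chloroprene | C=CC(Cl)=C | starting material
14 | buta-1,3-dien-2-ylmagnesium chloride | C=CC(=C)[Mg]Cl | intermediate
15 | methyl 8α-(triethylsilyloxy)labda-13(16),14-dien-19-oate | C=CC(=C)CC[C@@H]1[C@@]2(C)CCC[C@](C)(C(=O)OC)[C@@H]2CC[C@@]1(C)O[Si](CC)(CC)CC | intermediate
16 | 8α-(triethylsilyloxy)labda-13(16),14-dien-19-ol | C=CC(=C)CC[C@@H]1[C@@]2(C)CCC[C@](C)(CO)[C@@H]2CC[C@@]1(C)O[Si](CC)(CC)CC | intermediate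
17 | (E)-4-methoxycinnamic acid | COc1ccc(/C=C/C(=O)O)cc1 | starting material
18 | 8α-(triethylsilyloxy)labda-13(16),14-dien-19-yl (E)-4-methoxycinnamate | C=CC(=C)CC[C@@H]1[C@@]2(C)CCC[C@](C)(COC(=O)/C=C/c3ccc(OC)cc3)[C@@H]2CC[C@@]1(C)O[Si](CC)(CC)CC | intermediate
19 | 8α-hydroxylabda-13(16),14-dien-19-yl (E)-4-methoxycinnamate | C=CC(=C)CC[C@@H]1[C@@]2(C)CCC[C@](C)(COC(=O)/C=C/c3ccc(OC)cc3)[C@@H]2CC[C@@]1(C)O | target

**Count**
Total steps: 13.
Longest linear sequence: 12 steps, from 1 to 19 (steps 1–8 and 10–13); step 9 is the side branch.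

**Steps most likely to fail**

Step 3.
- What may go wrong: the o-quinone may tautomerise or dimerise before the peracid adds. The lactonisation may close on C9 instead of C8. It may also run on to the bis-lactone.
- Fallback: it cuts the same C12–C13 bond by dearomatisation and ozonolysis, and sets O-8 by epoxidation. It sets out from 1 and comes back at 6. Compound 1 is O-methylated (Me2SO4, aq NaOH) to O-methylpodocarpic acid F1. Birch reduction of its carboxylate (Li, NH3, t-BuOH) gives 12-methoxypodocarpa-8,12-dien-19-oic acid F2, and the crude carboxylate is alkylated (MeI, K2CO3, DMF) to the methyl ester F3. One equivalent of ozone (CH2Cl2–MeOH, pyridine, −78 °C, then Me2S) cleaves only the enol ether C12=C13. This gives dimethyl 13-oxo-12,13-secopodocarp-8-ene-12,19-dioate F4, with the tetrasubstituted C8=C9 alkene intact. Pinnick oxidation gives the C13 acid F5. Buffered mCPBA epoxidises C8=C9 from the α face, opposite the C20 methyl group, to the 8α,9α-epoxide F6. With DBU the carboxylate shields the C17 hydrogens, and the C11 hydrogen next to the ester is removed. E1cB opening of the C9–O bond then frees the 8α-alkoxide, which lactonises on the C12 ester to 6.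

Step 4.
- What may go wrong: hydrogen uptake may be slow at an alkene flanked by two fully substituted carbons, and the allylic C8–O bond may undergo hydrogenolysis.
- Fallback: the alkene reduction is moved behind the lactone reduction, so that the free 8α-OH steers a homogeneous catalyst. It sets out from 6 and comes back at 9. Compound 6 is first hydrodecarboxylated under the conditions of step 5. Thiophenol is added so that the homoallylic C17 radical is quenched before it can add to C9. This gives methyl 12-oxo-8α,12-epoxy-13,14,15,16-tetranorlabd-9(11)-en-19-oate F7. DIBAL (CH2Cl2, −78 → 0 °C) reduces the butenolide to the (Z)-ene-diol methyl 8α,12-dihydroxy-13,14,15,16-tetranorlabd-9(11)-en-19-oate F8. Hydroxyl-directed hydrogenation with [Ir(cod)(PCy3)(py)]PF6 (H2, CH2Cl2) then delivers hydrogen on the face of the 8α-OH group and gives 9.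

Step 2.
- What may go wrong: oxygen may be transferred to C11. The o-quinone may also be lost on isolation, through tautomerisation to the p-quinone methide (via C7–H) or through Diels–Alder dimerisation.
- Fallback: O-13 is installed through a C–C bond and a migration. It sets out from 2 and comes back at 3. Magnesium-mediated ortho-formylation (MgCl2, Et3N, paraformaldehyde, MeCN, reflux) gives methyl 13-formylpodocarpate F9. Dakin oxidation (H2O2, NaOH) gives the storable catechol methyl 12,13-dihydroxypodocarpa-8,11,13-trien-19-oate F10. This is oxidised with Ag2O in Et2O to 3 only immediately before step 3.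

Further compounds
F1 | step 3 | O-methylpodocarpic acid | COc1ccc2c(c1)[C@@]3(C)CCC[C@](C)(C(=O)O)[C@@H]3CC2
F2 | step 3 | 12-methoxypodocarpa-8,12-dien-19-oic acid | COC1=CCC2=C(C1)[C@@]3(C)CCC[C@](C)(C(=O)O)[C@@H]3CC2
F3 | step 3 | methyl 12-methoxypodocarpa-8,12-dien-19-oate | COC1=CCC2=C(C1)[C@@]3(C)CCC[C@](C)(C(=O)OC)[C@@H]3CC2
F4 | step 3 | dimethyl 13-oxo-12,13-secopodocarp-8-ene-12,19-dioate | O=CCC1=C(CC(=O)OC)[C@@]2(C)CCC[C@](C)(C(=O)OC)[C@@H]2CC1
F5 | step 3 | 12,13-secopodocarp-8-ene-12,13,19-trioic acid 12,19-dimethyl ester | OC(=O)CC1=C(CC(=O)OC)[C@@]2(C)CCC[C@](C)(C(=O)OC)[C@@H]2CC1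
F6 | step 3 | 8α,9α-epoxide of F5 | OC(=O)C[C@]12O[C@@]1(CC(=O)OC)[C@@]3(C)CCC[C@](C)(C(=O)OC)[C@@H]3CC2
F7 | step 4 | methyl 12-oxo-8α,12-epoxy-13,14,15,16-tetranorlabd-9(11)-en-19-oate | O=C1C=C2[C@@]3(C)CCC[C@](C)(C(=O)OC)[C@@H]3CC[C@@]2(C)O1
F8 | step 4 | methyl (9(11)Z)-8α,12-dihydroxy-13,14,15,16-tetranorlabd-9(11)-en-19-oate | OC/C=C1/[C@@]2(C)CCC[C@](C)(C(=O)OC)[C@@H]2CC[C@@]1(C)O
F9 | step 2 | methyl 13-formylpodocarpate | O=Cc1cc2c(cc1O)[C@@]3(C)CCC[C@](C)(C(=O)OC)[C@@H]3CC2
F10 | step 2 | methyl 12,13-dihydroxypodocarpa-8,11,13-trien-19-oate | Oc1cc2c(cc1O)[C@@]3(C)CCC[C@](C)(C(=O)OC)[C@@H]3CC2
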